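## Retrosynthetic overview

1. 12 ⇒ 10: ring C is closed last through the C3–C4 bond. A thiazolylidene carbene turns the aldehyde carbon of 10 into an acyl anion equivalent, which displaces a primary bromide; the C2 stereocentre is carried through untouched.
2. 10 ⇒ 7 + 8: the aryl ether bond (O1–C2) is made by Mitsunobu inversion of (S)-bromohydrin 7 with 2-hydroxy-4-methoxybenzaldehyde 8.
3. 7 ⇒ 6 ⇒ 4: a CBS reduction sets the only stereocentre; bromoketone 6 comes from one-carbon homologation of ester 4 with LiCH2Br.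
4. 4 ⇒ 1 + 2: the benzofuran is built by Sonogashira coupling and 5-endo-dig cyclisation.
5. Ring order: the furan ring of the benzofuran first (step 1), the pyranone ring C of the flavanone last (step 5).

Assumption: the target is the (2S)-flavanone exactly as encoded in the SMILES, and 1, 2 and 8 are taken as catalogue compounds. Ar below means 2-(4-methoxyphenyl)-1-benzofuran-5-yl.

## Route

Step 1
Reactants: 1 methyl 4-hydroxy-3-iodobenzoate; 2 1-ethynyl-4-methoxybenzene
Product: 4 methyl 2-(4-methoxyphenyl)-1-benzofuran-5-carboxylate, via o-alkynylphenol 3 (not isolated)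
Conditions: PdCl2(PPh3)2 (3 mol %), CuI (5 mol %), Et3N (3 equiv), DMF, 25 → 70 °C, Ar
Reagents that add atoms: none
Why: Sonogashira coupling at the aryl iodide is followed in the same pot by 5-endo-dig attack of the ester-acidified phenoxide on the alkyne (Castro–Stephens/Larock-type benzofuran annulation), which fixes the 2-aryl-5-carboxylate pattern; no stereocentre is formed.

Step 2
Reactants: 4 methyl 2-(4-methoxyphenyl)-1-benzofuran-5-carboxylate
Product: 6 2-bromo-1-[2-(4-methoxyphenyl)-1-benzofuran-5-yl]ethan-1-one, via lithium hemiketal alkoxide 5 (not isolated)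
Conditions: CH2Br2 (2.5 equiv), MeLi·LiBr (2.2 equiv, slow addition), THF, −78 °C; then AcOH, −78 °C → 25 °C
Reagents that add atoms: dibromomethane, BrCBr
Why: Br/Li exchange gives the carbenoid LiCH2Br, which adds once to the ester because tetrahedral adduct 5 is stable at −78 °C and collapses to the bromomethyl ketone only on acidic quench (ester to halomethyl ketone homologation with halomethyllithium made in situ); no stereocentre is formed.

Step 3
Reactants: 6 2-bromo-1-[2-(4-methoxyphenyl)-1-benzofuran-5-yl]ethan-1-one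
Product: 7 (1S)-2-bromo-1-[2-(4-methoxyphenyl)-1-benzofuran-5-yl]ethan-1-ol
Conditions: (3aS)-1-methyl-3,3-diphenyltetrahydro-1H,3H-pyrrolo[1,2-c][1,3,2]oxazaborole [(S)-Me-CBS] (10 mol %), BH3·SMe2 (0.7 equiv), THF, 0 °C, slow addition of 6; MeOH quench
Reagents that add atoms: none
Why: In this Corey–Bakshi–Shibata reduction the aryl group is the large and CH2Br the small substituent, so the (S)-oxazaborolidine delivers hydride to the face that gives the (S)-bromohydrin (S because CH2Br outranks aryl), expected at ≥95 % ee by analogy with other aryl halomethyl ketones.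

Step 4
Reactants: 7 (1S)-2-bromo-1-[2-(4-methoxyphenyl)-1-benzofuran-5-yl]ethan-1-ol; 8 2-hydroxy-4-methoxybenzaldehyde
Product: 10 2-{(1R)-2-bromo-1-[2-(4-methoxyphenyl)-1-benzofuran-5-yl]ethoxy}-4-methoxybenzaldehyde, via alkoxyphosphonium phenoxide 9 (not isolated)
Conditions: 8 (1.3 equiv), PPh3 (1.4 equiv), DIAD (1.4 equiv), toluene, −20 → 0 °C
Reagents that add atoms: none
Why: In this Mitsunobu etherification the acidic phenoxide of 8 displaces the alkoxyphosphonium group of 9 by SN2 with inversion (S → R) while the bromomethyl group is untouched, and the cold, non-polar medium is chosen to keep the electron-rich benzylic centre from ionising.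

Step 5
Reactants: 10 2-{(1R)-2-bromo-1-[2-(4-methoxyphenyl)-1-benzofuran-5-yl]ethoxy}-4-methoxybenzaldehyde
Product: 12 (2S)-7-methoxy-2-[2-(4-methoxyphenyl)-1-benzofuran-5-yl]-2,3-dihydro-4H-chromen-4-one, via Breslow intermediate 11 (not isolated)
Conditions: 3-benzyl-5-(2-hydroxyethyl)-4-methylthiazolium chloride (20 mol %), iPr2NEt (1.1 equiv), 1,4-dioxane, 60 °C, Ar; AcOH quench
Reagents that add atoms: none
Why: The thiazol-2-ylidene adds to the aldehyde to give Breslow intermediate 11, an acyl anion equivalent whose carbon displaces the primary bromide in a 6-exo-tet SN2 closure (carbene-catalysed intramolecular alkylation, the reaction type that converts 2-(2-sulfonyloxyethoxy)benzaldehydes into chroman-4-ones, extended here to a bromide), and loss of the carbene then gives the C4 ketone with the spectator stereocentre of (R)-10 becoming (2S) in 12 by a change of CIP priorities only, the weak amine base being chosen to avoid retro-oxa-Michael racemisation.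

## Compound list

1 | methyl 4-hydroxy-3-iodobenzoate | COC(=O)c1ccc(O)c(I)c1 | starting material
2 | 1-ethynyl-4-methoxybenzene | C#Cc1ccc(OC)cc1 | starting material
3 | methyl 4-hydroxy-3-[(4-methoxyphenyl)ethynyl]benzoate | COC(=O)c1ccc(O)c(C#Cc2ccc(OC)cc2)c1 | intermediate (not isolated)
4 | methyl 2-(4-methoxyphenyl)-1-benzofuran-5-carboxylate | COC(=O)c1ccc2oc(-c3ccc(OC)cc3)cc2c1 | intermediate
5 | lithium 2-bromo-1-methoxy-1-[2-(4-methoxyphenyl)-1-benzofuran-5-yl]ethan-1-olate (racemic at the hemiketal carbon) | [Li+].[O-]C(OC)(CBr)c1ccc2oc(-c3ccc(OC)cc3)cc2c1 | intermediate (not isolated)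
6 | 2-bromo-1-[2-(4-methoxyphenyl)-1-benzofuran-5-yl]ethan-1-one | O=C(CBr)c1ccc2oc(-c3ccc(OC)cc3)cc2c1 | intermediate
7 | (1S)-2-bromo-1-[2-(4-methoxyphenyl)-1-benzofuran-5-yl]ethan-1-ol | O[C@H](CBr)c1ccc2oc(-c3ccc(OC)cc3)cc2c1 | intermediate
8 | 2-hydroxy-4-methoxybenzaldehyde | COc1ccc(C=O)c(O)c1 | starting material
9 | {(1S)-2-bromo-1-[2-(4-methoxyphenyl)-1-benzofuran-5-yl]ethoxy}triphenylphosphonium 2-formyl-5-methoxyphenolate | c1ccccc1[P+](c1ccccc1)(c1ccccc1)O[C@H](CBr)c1ccc2oc(-c3ccc(OC)cc3)cc2c1.[O-]c1cc(OC)ccc1C=O | intermediate (not isolated)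
10 | 2-{(1R)-2-bromo-1-[2-(4-methoxyphenyl)-1-benzofuran-5-yl]ethoxy}-4-methoxybenzaldehyde | COc1ccc(C=O)c(O[C@@H](CBr)c2ccc3oc(-c4ccc(OC)cc4)cc3c2)c1 | intermediate
11 | {2-[(1R)-2-bromo-1-[2-(4-methoxyphenyl)-1-benzofuran-5-yl]ethoxy]-4-methoxyphenyl}[3-benzyl-5-(2-hydroxyethyl)-4-methyl-1,3-thiazol-2(3H)-ylidene]methanol | OC(=C1SC(CCO)=C(C)N1Cc1ccccc1)c1ccc(OC)cc1O[C@@H](CBr)c1ccc2oc(-c3ccc(OC)cc3)cc2c1 | intermediate (not isolated)
12 | (2S)-7-methoxy-2-[2-(4-methoxyphenyl)-1-benzofuran-5-yl]-2,3-dihydro-4H-chromen-4-one | COc1ccc(-c2cc3cc([C@@H]4CC(=O)c5ccc(OC)cc5O4)ccc3o2)cc1 | target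

## Summary

Total step count: 5. Longest linear sequence: 5 steps (1 → 4 → 6 → 7 → 10 → 12); 2 and 8 enter as purchased reagents.

The three steps most likely to fail, with fallbacks:

**Step 5 (carbene-catalysed ring closure).** The risks are a sluggish SN2 at the β-branched bromide, alkylation of the catalyst, and base-induced opening of 12 to the chalcone with loss of ee. The fallback sets out from 10 and comes back at 12, forming the same bond with a stoichiometric acyl anion. Aldehyde 10 is thioacetalised with propane-1,3-dithiol (I2 5 mol %, CH2Cl2, 25 °C) to 2-{2-[(1R)-2-bromo-1-Ar-ethoxy]-4-methoxyphenyl}-1,3-dithiane F1. LiN(iPr)2 (THF, −78 → −30 °C) lithiates C2 of the dithiane, which closes onto the bromide (6-exo-tet) to give the spiro dithioketal of the flavanone F2. MeI/CaCO3 in aqueous MeCN (45 °C) then unmasks ketone 12 without exposing it to base.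

**Step 4 (Mitsunobu etherification).** The carbinol is electron-rich and benzylic and the phenol is hindered and hydrogen-bonded, so the risks are partial SN1 with loss of ee, elimination, and low conversion. The fallback sets out from 7 and comes back at 12, making the C–C bond first and the C–O bond last and intramolecularly. Bromohydrin 7 is closed with K2CO3 in MeOH (0 °C) to (2S)-2-Ar-oxirane F3. Separately, 8 is converted with propane-1,3-dithiol and BF3·OEt2 into 2-(1,3-dithian-2-yl)-5-methoxyphenol F4. The O,C-dilithio derivative of F4 (n-BuLi 2.2 equiv, THF, −78 → −20 °C) opens F3 at its CH2 terminus to the (1R)-hydroxy dithiane F5. MeI/CaCO3 in aqueous MeCN frees the (3R)-β-hydroxy ketone F6. PPh3/DIAD (THF, 0 °C) closes ring C by intramolecular Mitsunobu reaction with inversion to (2S)-12; the fast six-membered closure should outrun ionisation.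

**Step 2 (carbenoid homologation).** The risks are decomposition of LiCH2Br before it adds to the electron-rich ester, and double addition. The fallback sets out from 4 and comes back at 6 through a sulfoxonium ylide. Ester 4 acylates dimethylsulfoxonium methylide (Me3S(O)I, KOtBu, THF, reflux) to give the β-keto sulfoxonium ylide F7. HBr (48 % aqueous, THF, 50 °C) protonates F7, and bromide then displaces dimethyl sulfoxide at carbon to give 6.

## Further compounds

F1 | step 5 | 2-{2-[(1R)-2-bromo-1-[2-(4-methoxyphenyl)-1-benzofuran-5-yl]ethoxy]-4-methoxyphenyl}-1,3-dithiane | COc1ccc(C2SCCCS2)c(O[C@@H](CBr)c2ccc3oc(-c4ccc(OC)cc4)cc3c2)c1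
F2 | step 5 | (2S)-7-methoxy-2-[2-(4-methoxyphenyl)-1-benzofuran-5-yl]spiro[chromane-4,2'-[1,3]dithiane] | COc1ccc2c(c1)O[C@@H](CC21SCCCS1)c1ccc2oc(-c3ccc(OC)cc3)cc2c1
F3 | step 4 | (2S)-2-[2-(4-methoxyphenyl)-1-benzofuran-5-yl]oxirane | O1C[C@@H]1c1ccc2oc(-c3ccc(OC)cc3)cc2c1
F4 | step 4 | 2-(1,3-dithian-2-yl)-5-methoxyphenol | COc1ccc(C2SCCCS2)c(O)c1
F5 | step 4 | (1R)-2-[2-(2-hydroxy-4-methoxyphenyl)-1,3-dithian-2-yl]-1-[2-(4-methoxyphenyl)-1-benzofuran-5-yl]ethan-1-ol | O[C@H](CC1(SCCCS1)c1ccc(OC)cc1O)c1ccc2oc(-c3ccc(OC)cc3)cc2c1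
F6 | step 4 | (3R)-3-hydroxy-1-(2-hydroxy-4-methoxyphenyl)-3-[2-(4-methoxyphenyl)-1-benzofuran-5-yl]propan-1-one | O[C@H](CC(=O)c1ccc(OC)cc1O)c1ccc2oc(-c3ccc(OC)cc3)cc2c1
F7 | step 2 | dimethylsulfoxonium 2-[2-(4-methoxyphenyl)-1-benzofuran-5-yl]-2-oxoethylide | CS(C)(=O)=CC(=O)c1ccc2oc(-c3ccc(OC)cc3)cc2c1
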